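Product is what this chain delivers, and I wanted its amount after 1.0 h in two flasks that differ in their charge of coupling partner.

    initiator → 2 initiating radical (k1 = 3.30 × 10⁻⁴ s⁻¹)
    starting material + initiating radical → capped initiator + first chain carrier (k2 = 75700 M⁻¹ s⁻¹)
    coupling partner + first chain carrier → product + second chain carrier (k3 = 3730 M⁻¹ s⁻¹)
    starting material + second chain carrier → by-product + first chain carrier (k4 = 14700 M⁻¹ s⁻¹)
    2 second chain carrier → ended chains A (k5 = 4 × 10⁸ M⁻¹ s⁻¹)
    2 first chain carrier → ended chains B (k6 = 1.8 × 10⁸ M⁻¹ s⁻¹)
all flasks: starting material 1.0 M; initiator 2 mol%; time 1.0 h

| flask | coupling partner |
|---|---|
| south-east | 0.700 equiv |
| north | 0.840 equiv |
- percentages count the starting material that a species holds: one ended chains B counts as two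
- where a step has two of a species, its rate is k times that concentration squared, and two are used at each turn
- run time (south-east): 1.0 h
- which of these there is most of at the end, counted by the starting material in it, south-east (product / starting material / first chain carrier)
- which of these there is most of at the end, counted by the starting material in it, north (product / starting material / first chain carrier)
- amount of the one of these that there is most of at the end, in percent of the starting material charged, south-east
- amount of the one of these that there is most of at the end, in percent of the starting material charged, north

I laddered the lifetimes at the south-east start, fastest first. The second chain carrier lasted 6.80 × 10⁻⁵ s against starting material, while the first chain carrier waited 3.83 × 10⁻⁴ s for coupling partner. So the first chain carrier was the resting state, and the ending of second chain carriers ran at 0.0701 of the ending of first ones.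

Next came the balance. Two radicals per turn of initiator met two carriers lost per ending, so the first chain carrier stood at the square root of initiator constant times initiator concentration over ending constant: 1.91 × 10⁻⁷ M. A carrier lived 0.0145 s against ending, so that level followed the initiator closely.

Below that rung, coupling partner fell pseudo-first-order with a life of 0.389 h, a figure with no coupling partner concentration in it. Slowest of the ladder, the initiator thinned the carrier level with a time constant of 1.68 h. The run stood between these two, so I kept the carriers' balance for the whole run, let the initiator's decline act through it from the start, and could drop neither time.

Summing over that falling level gave 1.94. I call this the exposure Λ, the time integral of coupling constant times first chain carrier level. The share of coupling partner left is e to the minus Λ, 14.4 %, in either flask. Product then came to 59.9 % in south-east and 71.9 % in north. Each product cost one starting material and each initiator radical another, leaving 37.3 % and 25.3 %, so product led in both .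

The forecast gave 59.6 % for south-east and 71.2 % for north, in its words “Product dominates in both runs”.

The flasks gave product at 59.6 % in south-east, with 37.7 % starting material, and product at 71.1 % in north, with 26.3 %.

South-east and north kept 14.9 % and 15.3 % of their coupling partner, as a Λ of 1.94 with no charge in it asks, so the gap between them is the charge: north with south-east's equivalents gave 59.6 % product in place of 71.1 %. Carried to a neighbour, south-east with 0.280 equiv of coupling partner, the same Λ gave me 24.0 % product and 73.2 % starting material, so the lead changes hands. The run gave 24.0 % product, 73 % left, and starting material as the leader.

The numbers of this flask are assumed; what happens was integrated by code.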